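**Target:** (2R,3R)-3,7-dihydroxy-2-[4-hydroxy-3,5-bis(3-methylbut-2-en-1-yl)phenyl]-8-(3-methylbut-2-en-1-yl)-2,3-dihydro-4H-chromen-4-one, the 2,3-trans dihydroflavonol (C30H36O5).

## Retrosynthetic overview

1. Open O1–C2: the target comes from a p-quinone methide (dearomatised B ring) carrying an (R)-α-hydroxy ketone. The quinone methide forms by acid dehydration of a (2R)-2,3-dihydroxy-1,3-diarylpropan-1-one, so the benzylic centre needs no prior control.
2. Cut C2–C3: a direct zinc-catalysed asymmetric aldol joins a glycolyl aryl ketone (A ring) and a 3,5-diprenylbenzaldehyde (B ring). Aldol, MOM removal and ring closure run in one pot.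
3. The A-ring donor comes from the C2v-symmetric 2-prenylresorcinol bis-MOM ether, made from resorcinol by two directed lithiations (prenylation, then desymmetrising glycolylation).
4. The B-ring aldehyde comes from 3,5-dibromo-4-hydroxybenzaldehyde by MOM protection and double Stille prenylation.
5. Ring order: both benzene rings are bought; the only ring made is the dihydropyranone (C ring), closed last.

Assumption: compounds whose carbon atoms end up in the target (prenyl sources and the glycolyl Weinreb amide included) are numbered reactants, "Reagents that add atoms" lists only the other, un-numbered reagents, and "prenyl" means 3-methylbut-2-en-1-yl.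

## Route

Step 1
Reactants: 1 resorcinol
Product: 3 1,3-bis(methoxymethoxy)benzene, via 3-(methoxymethoxy)phenol 2 (not isolated)
Conditions: NaH (2.5 equiv), MOMCl (2.4 equiv), DMF, 0 °C → rt
Reagents that add atoms: chloromethyl methyl ether (MOMCl), COCCl
Why: Williamson-type O-alkylation of both phenoxides with the reactive α-chloro ether; no stereocentre.

Step 2
Reactants: 3 1,3-bis(methoxymethoxy)benzene; 4 prenyl bromide (1-bromo-3-methylbut-2-ene)
Product: 6 1,3-bis(methoxymethoxy)-2-(3-methylbut-2-en-1-yl)benzene, via 2-lithio arene 5 (not isolated)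
Conditions: n-BuLi (1.1 equiv), THF, 0 °C → rt; then 4, −78 °C → rt
Reagents that add atoms: none
Why: Directed ortho-metalation removes the C2–H flanked by both OMOM groups, and the aryllithium is alkylated (SN2) by the primary allylic bromide.

Step 3
Reactants: 6 1,3-bis(methoxymethoxy)-2-(3-methylbut-2-en-1-yl)benzene; 7 2-[(tert-butyldimethylsilyl)oxy]-N-methoxy-N-methylacetamide
Product: 10 2-hydroxy-1-[2,4-bis(methoxymethoxy)-3-(3-methylbut-2-en-1-yl)phenyl]ethan-1-one, via 4-lithio arene 8 (not isolated), via TBS ether ketone 9 (not isolated)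
Conditions: n-BuLi, TMEDA, THF, −20 → 0 °C; 7, −78 → 0 °C; AcOH then TBAF, 0 °C
Reagents that add atoms: none
Why: Directed ortho-metalation next to OMOM (C4 and C6 are equivalent in the C2v-symmetric arene, so monolithiation gives a single desymmetrised product), then Weinreb ketone synthesis through the chelated tetrahedral intermediate and buffered fluoride desilylation; no stereocentre.

Step 4
Reactants: 11 3,5-dibromo-4-hydroxybenzaldehyde
Product: 12 3,5-dibromo-4-(methoxymethoxy)benzaldehyde
Conditions: MOMCl (1.5 equiv), K2CO3 (2 equiv), DMF, 0 °C → rt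
Reagents that add atoms: chloromethyl methyl ether (MOMCl), COCCl
Why: O-alkylation of the acidic 2,6-dibromophenoxide by MOMCl; the aldehyde is untouched.

Step 5
Reactants: 12 3,5-dibromo-4-(methoxymethoxy)benzaldehyde; 13 tributyl(3-methylbut-2-en-1-yl)stannane
Product: 15 4-(methoxymethoxy)-3,5-bis(3-methylbut-2-en-1-yl)benzaldehyde, via mono-prenyl bromide 14 (not isolated)
Conditions: 13 (2.4 equiv), Pd(PPh3)4 (8 mol%), DMF, 95 °C
Reagents that add atoms: none
Why: Double Stille cross-coupling, in which the para-formyl group activates both C–Br bonds and the allylstannane transfers its less hindered α (prenyl) terminus.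

Step 6
Reactants: 10 2-hydroxy-1-[2,4-bis(methoxymethoxy)-3-(3-methylbut-2-en-1-yl)phenyl]ethan-1-one (1.3 equiv); 15 4-(methoxymethoxy)-3,5-bis(3-methylbut-2-en-1-yl)benzaldehyde
Product: 19 (2R,3R)-3,7-dihydroxy-2-[4-hydroxy-3,5-bis(3-methylbut-2-en-1-yl)phenyl]-8-(3-methylbut-2-en-1-yl)-2,3-dihydro-4H-chromen-4-one, via (2R)-aldol adduct 16 (not isolated), via deprotected pentol 17 (not isolated), via p-quinone methide 18 (not isolated)
Conditions: (S,S)-linked-BINOL (10 mol%), Et2Zn (20 mol%), THF, −20 °C; then 3 M HCl in MeOH, 45 °C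
Reagents that add atoms: none
Why: Proposed new method: the Et2Zn/linked-BINOL direct catalytic asymmetric aldol of 2-hydroxy-2'-alkoxyacetophenone donors (closest known reaction type; as I recall it, the (S,S)-ligand fixes the α-carbinol as 2R in both syn and anti adducts of the 2'-methoxy parent) is extended here to an aromatic aldehyde and telescoped with an acid cascade in which HCl/MeOH removes the three MOM groups and the 4-hydroxybenzylic alcohol loses water to a dearomatised p-quinone methide (closest known types: HCl/MeOH cyclisation of MOM-protected 2'-hydroxychalcone epoxides to dihydroflavonols, and oxa-1,6-additions to p-quinone methides), which erases the benzylic centre so that the 2'-OH closes the ring by 6-exo oxa-1,6-addition with rearomatisation, placing the aryl group trans-diequatorial to the catalyst-set (R)-carbinol; only the enolate-face selectivity of the aldol must be high, and the 2,3-trans (2R,3R) isomer is both the kinetic and, through reversible ring opening, the thermodynamic product.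

## Compound list

1 | resorcinol (benzene-1,3-diol) | Oc1cccc(O)c1 | starting material
2 | 3-(methoxymethoxy)phenol | COCOc1cccc(O)c1 | intermediate (not isolated)
3 | 1,3-bis(methoxymethoxy)benzene | COCOc1cccc(OCOC)c1 | intermediate
4 | prenyl bromide (1-bromo-3-methylbut-2-ene) | CC(C)=CCBr | starting material
5 | [2,6-bis(methoxymethoxy)phenyl]lithium | [Li]c1c(OCOC)cccc1OCOC | intermediate (not isolated)
6 | 1,3-bis(methoxymethoxy)-2-(3-methylbut-2-en-1-yl)benzene | COCOc1cccc(OCOC)c1CC=C(C)C | intermediate
7 | 2-[(tert-butyldimethylsilyl)oxy]-N-methoxy-N-methylacetamide | CON(C)C(=O)CO[Si](C)(C)C(C)(C)C | starting material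
8 | [2,4-bis(methoxymethoxy)-3-(3-methylbut-2-en-1-yl)phenyl]lithium | [Li]c1ccc(OCOC)c(CC=C(C)C)c1OCOC | intermediate (not isolated)
9 | 2-[(tert-butyldimethylsilyl)oxy]-1-[2,4-bis(methoxymethoxy)-3-(3-methylbut-2-en-1-yl)phenyl]ethan-1-one | COCOc1ccc(C(=O)CO[Si](C)(C)C(C)(C)C)c(OCOC)c1CC=C(C)C | intermediate (not isolated)
10 | 2-hydroxy-1-[2,4-bis(methoxymethoxy)-3-(3-methylbut-2-en-1-yl)phenyl]ethan-1-one | COCOc1ccc(C(=O)CO)c(OCOC)c1CC=C(C)C | intermediate
11 | 3,5-dibromo-4-hydroxybenzaldehyde | O=Cc1cc(Br)c(O)c(Br)c1 | starting material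
12 | 3,5-dibromo-4-(methoxymethoxy)benzaldehyde | COCOc1c(Br)cc(C=O)cc1Br | intermediate
13 | tributyl(3-methylbut-2-en-1-yl)stannane | CCCC[Sn](CCCC)(CCCC)CC=C(C)C | starting material
14 | 3-bromo-4-(methoxymethoxy)-5-(3-methylbut-2-en-1-yl)benzaldehyde | COCOc1c(Br)cc(C=O)cc1CC=C(C)C | intermediate (not isolated)
15 | 4-(methoxymethoxy)-3,5-bis(3-methylbut-2-en-1-yl)benzaldehyde | COCOc1c(CC=C(C)C)cc(C=O)cc1CC=C(C)C | intermediate
16 | (2R)-2,3-dihydroxy-1-[2,4-bis(methoxymethoxy)-3-prenylphenyl]-3-[4-(methoxymethoxy)-3,5-diprenylphenyl]propan-1-one, C3-epimer mixture (syn-(2R,3S) expected major) | COCOc1ccc(C(=O)[C@H](O)C(O)c2cc(CC=C(C)C)c(OCOC)c(CC=C(C)C)c2)c(OCOC)c1CC=C(C)C | intermediate (not isolated)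
17 | (2R)-1-(2,4-dihydroxy-3-prenylphenyl)-2,3-dihydroxy-3-(4-hydroxy-3,5-diprenylphenyl)propan-1-one, C3-epimer mixture | CC(C)=CCc1cc(C(O)[C@@H](O)C(=O)c2ccc(O)c(CC=C(C)C)c2O)cc(CC=C(C)C)c1O | intermediate (not isolated)
18 | 4-[(2R)-3-(2,4-dihydroxy-3-prenylphenyl)-2-hydroxy-3-oxopropylidene]-2,6-diprenylcyclohexa-2,5-dien-1-one (p-quinone methide) | CC(C)=CCC1=CC(=C[C@@H](O)C(=O)c2ccc(O)c(CC=C(C)C)c2O)C=C(CC=C(C)C)C1=O | intermediate (not isolated)
19 | (2R,3R)-3,7-dihydroxy-2-[4-hydroxy-3,5-bis(3-methylbut-2-en-1-yl)phenyl]-8-(3-methylbut-2-en-1-yl)-2,3-dihydro-4H-chromen-4-one | CC(C)=CCc1cc([C@H]2Oc3c(ccc(O)c3CC=C(C)C)C(=O)[C@@H]2O)cc(CC=C(C)C)c1O | target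

## Step count and risks

Total steps: 6. Longest linear sequence: 4 (steps 1, 2, 3, 6); the B-ring branch is steps 4 and 5.

**Most likely to fail, 1: step 6.** The aromatic aldehyde may react slowly or with lower enolate-face selectivity than the aliphatic acceptors this catalyst class is known for. The ligand's sense of induction with donor 10 must be confirmed on the first run; if it is opposite, use the (R,R)-ligand. The benzylic alcohol may ionise sluggishly next to the ketone, and the hot acid can cyclise prenyl groups onto neighbouring phenols.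

Fallback: deliver the oxygen by enone epoxidation instead of aldol. It sets out from 6 and 15. Aryllithium 8, made from 6 as in step 3, is trapped with N-methoxy-N-methylacetamide to give the methyl ketone 1-[2,4-bis(methoxymethoxy)-3-prenylphenyl]ethan-1-one F1. Claisen–Schmidt condensation of F1 with 15 (KOH, EtOH) gives the (E)-chalcone F2. Juliá–Colonna epoxidation (poly-L-leucine, urea–H2O2, DBU, THF) is nucleophilic and leaves the prenyl groups alone, and gives the (αR,βS)-epoxychalcone F3. The HCl/MeOH stage of step 6 then removes the MOM groups and opens the epoxide at the benzylic carbon to the same p-quinone methide, so the fallback comes back to the route at 18 and proceeds to 19.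

**Most likely to fail, 2: step 5.** The double Stille coupling may stop at mono-coupled 14, give some branched (1,1-dimethylallyl) isomer, or isomerise the prenyl double bond into conjugation at 95 °C.

Fallback: install allyl groups and convert them afterwards. It sets out from 12. Stille coupling with allyltributylstannane, which has no α/γ ambiguity, passes through the mono-allyl bromide 3-allyl-5-bromo-4-(methoxymethoxy)benzaldehyde F7 and gives 3,5-diallyl-4-(methoxymethoxy)benzaldehyde F8. Olefin cross-metathesis of F8 with excess 2-methyl-2-butene (Grubbs II, CH2Cl2, 40 °C) turns both allyl groups into prenyl groups, and the fallback comes back at 15.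

**Most likely to fail, 3: step 3.** The doubly activated ArCH2–CH= protons of the prenyl group may be removed in competition with the ring C4–H, and the long metalation with TMEDA can lower the acylation yield.

Fallback: fix the metalation site with a halogen before the prenyl group is present. It sets out from 3. NBS (MeCN, 0 °C) brominates para to one OMOM group to give 1-bromo-2,4-bis(methoxymethoxy)benzene F4. LDA (THF, −78 °C) deprotonates between the two OMOM groups to give [3-bromo-2,6-bis(methoxymethoxy)phenyl]lithium F5, which prenyl bromide 4 alkylates to 1-bromo-2,4-bis(methoxymethoxy)-3-prenylbenzene F6. Bromine–lithium exchange on F6 (n-BuLi, THF, −78 °C, minutes) gives the aryllithium regiospecifically, so the fallback comes back at 8 and continues with 7 to 10 as in step 3.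

## Further compounds

F1 | step 6 | 1-[2,4-bis(methoxymethoxy)-3-(3-methylbut-2-en-1-yl)phenyl]ethan-1-one | COCOc1ccc(C(C)=O)c(OCOC)c1CC=C(C)C
F2 | step 6 | (E)-1-[2,4-bis(methoxymethoxy)-3-prenylphenyl]-3-[4-(methoxymethoxy)-3,5-diprenylphenyl]prop-2-en-1-one | COCOc1ccc(C(=O)/C=C/c2cc(CC=C(C)C)c(OCOC)c(CC=C(C)C)c2)c(OCOC)c1CC=C(C)C
F3 | step 6 | [2,4-bis(methoxymethoxy)-3-prenylphenyl][(2R,3S)-3-[4-(methoxymethoxy)-3,5-diprenylphenyl]oxiran-2-yl]methanone | COCOc1ccc(C(=O)[C@@H]3O[C@H]3c2cc(CC=C(C)C)c(OCOC)c(CC=C(C)C)c2)c(OCOC)c1CC=C(C)C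
F4 | step 3 | 1-bromo-2,4-bis(methoxymethoxy)benzene | COCOc1ccc(Br)c(OCOC)c1
F5 | step 3 | [3-bromo-2,6-bis(methoxymethoxy)phenyl]lithium | [Li]c1c(OCOC)ccc(Br)c1OCOC
F6 | step 3 | 1-bromo-2,4-bis(methoxymethoxy)-3-(3-methylbut-2-en-1-yl)benzene | COCOc1ccc(Br)c(OCOC)c1CC=C(C)C
F7 | step 5 | 3-allyl-5-bromo-4-(methoxymethoxy)benzaldehyde | COCOc1c(Br)cc(C=O)cc1CC=C
F8 | step 5 | 3,5-diallyl-4-(methoxymethoxy)benzaldehyde | COCOc1c(CC=C)cc(C=O)cc1CC=C
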